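Late in both earlier runs the pool, meaning c(starting material) + c(target) + c(isomer of the product) in percent of the charge, sinks slowly, and that slow sinking is the quantity to carry to the new flask.

| setting | north-west | south-east | flask |
|---|---|---|---|
| starting material | 0.014 M (fed, over 50 min) | 0.022 M (fed, over 50 min) | 0.010 M (fed, over 50 min) |
| protic impurity | 0.20 mM | 0.20 mM | 0.200 mM |
| remark | run made earlier; the fed solution adds 0.10 times the starting volume | run made earlier; the fed solution adds 0.10 times the starting volume | the fed solution adds 0.10 times the starting volume |
| time |  |  | 2.5 h |

- north-west (time / min: starting material / %, target / %, isomer of the product / %): 10.0: 4.2, 1.5, 15.3; 20.0: 2.0, 2.9, 35.3; 30.0: 6.2, 2.2, 51.0; 60.0: 6.1, 2.3, 86.1; 120: 6.5, 2.9, 83.4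
- south-east (time / min: starting material / %, target / %, isomer of the product / %): 10.0: 1.9, 0, 15.9; 20.0: 4.4, 1.1, 34.8; 30.0: 6.4, 0.3, 49.7; 60.0: 6.8, 2.6, 88.6; 120: 5.2, 1.1, 83.9

(scatter of a reading: 1 percentage point)

- charges are per starting volume, the dose included; the dosed solution carries all of it
- the numbers in the tables scatter by 1 percentage point (one standard deviation)
- the reaction counts as stopped when no species that holds the starting material changes by six tenths of a point or more over the second half of the time
- percentages count the whole charge, also what has not yet gone in

1. at 2.5 h, what has stopped the reaction, if anything has (forward and back rates have come level / it is still moving / all of the starting material has reacted)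
2. share of the starting material used up at 2.5 h
3. target at 2.5 h, in percent of the starting material charged
4. isomer of the product at 2.5 h, in percent of the starting material charged
5. over-reaction product at 2.5 h, in percent of the starting material charged
6. amount of target if the flask were left three thousand times as long, in percent of the starting material charged

1. Averaged over the two earlier runs, the pool stands at 96.2% at 60.0 min and 91.5% at 120 min.

2. Charges of 0.014 M and 0.022 M end at similar percentages, so the loss is treated as pseudo-first-order in the pool.

3. 19.8 h is the drain time, the time in which the pool falls by a factor e. With a scatter of 1 percentage point on each reading, it is a reading and not a constant.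

4. My reckoning for the new flask counts the pool's loss as over-reaction product. If the whole charge had stood in the flask from the start, the loss at 2.5 h would be 11.9%, the upper end of the bracket at this drain time.

5. If the whole charge had arrived at the end of the dose, the loss would be 8.09%, the lower end at this drain time. The dose is far shorter than the drain time, so at this drain time the two ends lie 3.8 points apart.

6. A steady dose enters on average at half the dosing time, which tightens the estimate to 10.0%.

7. The forecast says it is still moving, with conversion 94%, target 2.2%, isomer of the product 82.5%, over-reaction product 9.5% and long-term target 2%. Its over-reaction value, on the grounds that the loss “points to a slow over-reaction”, stands inside the bracket, a little below my tightened value.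

8. The result for the flask at 2.5 h is: it is still moving, with conversion 93.5%, target 2.57%, isomer of the product 79.7% and over-reaction product 9.40%; its long-term target is 0%. The over-reaction product lies inside the bracket.

    target → over-reaction product (k = 0.0283 min⁻¹)
    target ⇌ isomer of the product (K = 24.0, k = 0.0160 min⁻¹)
    starting material ⇌ target (K = 0.510, k = 0.0408 min⁻¹)
    isomer of the product ⇌ starting material (k = 0.146 min⁻¹)
    starting material + protic impurity → quenched substrate (k = 27.2 M⁻¹ min⁻¹)

The flask's pool at 2.50 h is 88.8%, against 90.0% from the tightened reckoning. Its loss of 11.2% holds over-reaction product 9.40% and quenched substrate 1.79%. The neighbouring flask is the same one left until 10 h. Carried on for a further 7.50 h, the drain time puts its pool at 60.8%. That neighbouring flask holds a pool of 61.2%, with over-reaction product at 36.8%.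

The data come from a simulation on assumed constants.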